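Retrosynthesis: the three O-benzyl and two O-methyl bonds are cut first, then the C1–C6 bond of ring A, then the depside C(=O)–O bond (acylketene plus ring-B phenol), then the chain C4–C5 and C6–C7 bonds (two Claisen acylations of a dioxinone), and on ring B the C3–O and C1–carboxyl bonds back to divarinol.
Enabling feature: ring A is a 2,4-dioxygenated 6-propylbenzoate, so its C1–C6 and carboxyl carbon map onto C2–C7 and C1 of a 3,5,7-trioxodecanoate (the ring C2 and C4 oxygens are the chain C3 and C5 carbonyls, propyl-bearing C6 is the chain C7 ketone), and the carboxyl carbon is the hindered depside ester carbon.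
Forward: ring B is carried intact from divarinol (hydroxylation between the two oxygens by directed lithiation, then formylation, oxidation and benzylation); the ten-carbon chain is built on the dioxinone; the two are joined as an unhindered aryl β-keto ester; ring A is closed last around that ester; methylation and hydrogenolysis finish.
Stereochemistry: the target has no stereocentre; the two transient ones of the aldol adduct are erased on aromatization.

Key step: step 12

Remark: the 1,3-dicarbonyl compounds 17, 19, 20, 21 and 22 are drawn as keto tautomers although they should exist largely as enols; divarinol is taken as purchasable.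

Step 1
Reactants: 1 5-propylbenzene-1,3-diol (divarinol)
Product: 2 1,3-bis(benzyloxy)-5-propylbenzene
Conditions: BnBr, K2CO3, DMF, rt to 60 °C
Reagents that add atoms: benzyl bromide, BrCc1ccccc1
Why: Williamson etherification of both phenols is routine and installs the groups that are later removed together by hydrogenolysis.

Step 2
Reactants: 2 1,3-bis(benzyloxy)-5-propylbenzene
Product: 5 2,6-bis(benzyloxy)-4-propylphenol, via aryllithium 3 (not isolated), via dimethyl arylboronate 4 (not isolated)
Conditions: n-BuLi, TMEDA, THF, 0 °C to rt; B(OMe)3, −78 °C to rt; H2O2, AcOH, 0 °C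
Reagents that add atoms: n-butyllithium, [Li]CCCC (lithium of 3 only); trimethyl borate, COB(OC)OC (boron and methoxy groups of 4 only); hydrogen peroxide, OO (phenol oxygen of 5)
Why: Directed ortho-metalation should occur at the carbon flanked by both alkoxy groups, and borylation followed by boronate oxidation (1,2-shift of aryl from boron to oxygen) turns the aryllithium into the phenol without touching the benzyl ethers.

Step 3
Reactants: 5 2,6-bis(benzyloxy)-4-propylphenol
Product: 6 2-(allyloxy)-1,3-bis(benzyloxy)-5-propylbenzene
Conditions: allyl bromide, K2CO3, DMF, rt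
Reagents that add atoms: allyl bromide, C=CCBr
Why: Williamson O-allylation masks the central phenol with a group that survives formylation, oxidation and esterification and is orthogonal to benzyl.

Step 4
Reactants: 6 2-(allyloxy)-1,3-bis(benzyloxy)-5-propylbenzene
Product: 8 3-(allyloxy)-2,4-bis(benzyloxy)-6-propylbenzaldehyde, via iminium salt 7 (not isolated)
Conditions: POCl3, DMF, 0 to 70 °C; aq NaOAc
Reagents that add atoms: N,N-dimethylformamide, CN(C)C=O (formyl carbon; Me2N=CH unit of 7); water, O (carbonyl oxygen of 8); phosphoryl chloride, O=P(Cl)(Cl)Cl (chloride counter-ion of 7 only)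
Why: Vilsmeier–Haack formylation can only attack the two equivalent free ring positions, each ortho to one and para to the other benzyloxy group, as in the formylation of 3,4,5-trialkoxytoluenes.

Step 5
Reactants: 8 3-(allyloxy)-2,4-bis(benzyloxy)-6-propylbenzaldehyde
Product: 9 3-(allyloxy)-2,4-bis(benzyloxy)-6-propylbenzoic acid
Conditions: NaClO2, NaH2PO4, 2-methyl-2-butene, t-BuOH/H2O, rt
Reagents that add atoms: sodium chlorite, [Na+].[O-]Cl=O
Why: Pinnick oxidation converts the hindered, electron-rich aldehyde into the acid while the alkene scavenger intercepts hypochlorous acid before it can chlorinate the ring or the allyl group.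

Step 6
Reactants: 9 3-(allyloxy)-2,4-bis(benzyloxy)-6-propylbenzoic acid
Product: 10 benzyl 3-(allyloxy)-2,4-bis(benzyloxy)-6-propylbenzoate
Conditions: BnBr, K2CO3, DMF, rt
Reagents that add atoms: benzyl bromide, BrCc1ccccc1
Why: SN2 alkylation of the carboxylate forms the ester at oxygen and is therefore insensitive to the two ortho substituents that would slow an acyl-substitution esterification.

Step 7
Reactants: 10 benzyl 3-(allyloxy)-2,4-bis(benzyloxy)-6-propylbenzoate
Product: 11 benzyl 2,4-bis(benzyloxy)-3-hydroxy-6-propylbenzoate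
Conditions: Pd(PPh3)4 (5 mol%), morpholine, THF, rt
Reagents that add atoms: none
Why: Tsuji–Trost deallylation, in which zerovalent palladium ionizes the aryl allyl ether to a π-allyl complex that morpholine captures, should leave the benzyl ethers and the benzyl ester untouched.

Step 8
Reactants: 12 butanoyl chloride
Product: 13 N-methoxy-N-methylbutanamide
Conditions: MeNHOMe·HCl, pyridine, CH2Cl2, 0 °C to rt
Reagents that add atoms: N,O-dimethylhydroxylamine hydrochloride, CNOC.Cl
Why: Weinreb amide formation by N-acylation gives an acyl donor that stops at the ketone stage in the later Claisen step.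

Step 9
Reactants: 14 2,2,6-trimethyl-4H-1,3-dioxin-4-one; 15 acetyl chloride
Product: 17 2,2-dimethyl-6-(2-oxopropyl)-4H-1,3-dioxin-4-one, via lithium dienolate 16 (not isolated)
Conditions: LiN(SiMe3)2, THF, −78 °C; 15 (0.5 equiv), −78 °C; aq NH4Cl
Reagents that add atoms: lithium bis(trimethylsilyl)amide, [Li]N([Si](C)(C)C)[Si](C)(C)C (lithium of 16 only)
Why: Deprotonation of the 6-methyl group gives the vinylogous ester enolate, whose terminal carbon is C-acylated by acetyl chloride (vinylogous Claisen acylation), half an equivalent of chloride being used because the more acidic product quenches a second equivalent of enolate.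

Step 10
Reactants: 17 2,2-dimethyl-6-(2-oxopropyl)-4H-1,3-dioxin-4-one; 13 N-methoxy-N-methylbutanamide
Product: 19 6-(2,4-dioxoheptyl)-2,2-dimethyl-4H-1,3-dioxin-4-one, via dilithium dianion 18 (not isolated)
Conditions: LiN(i-Pr)2 (3 equiv), THF, −78 °C; 13, −78 to −20 °C; 1 M HCl
Reagents that add atoms: lithium diisopropylamide, [Li]N(C(C)C)C(C)C (lithium of 18 only)
Why: The dianion reacts at its more basic terminal carbanion with the Weinreb amide (crossed Claisen acylation of a 1,3-dicarbonyl dianion), and the chelated tetrahedral adduct prevents over-addition.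

Step 11
Reactants: 19 6-(2,4-dioxoheptyl)-2,2-dimethyl-4H-1,3-dioxin-4-one; 11 benzyl 2,4-bis(benzyloxy)-3-hydroxy-6-propylbenzoate
Product: 21 benzyl 2,4-bis(benzyloxy)-6-propyl-3-[(3,5,7-trioxodecanoyl)oxy]benzoate, via acylketene 20 (not isolated)
Conditions: 19 (1.5 equiv), 11 (1.0 equiv), toluene (0.3 M), 110 °C; evaporate, use crude
Reagents that add atoms: none
Why: Thermal retro-hetero-Diels–Alder loss of acetone from the dioxinone gives an acylketene that the phenol captures by nucleophilic addition, so the depside ester is made as an unhindered β-keto ester before any ortho substituent of ring A exists.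

Step 12
Reactants: 21 benzyl 2,4-bis(benzyloxy)-6-propyl-3-[(3,5,7-trioxodecanoyl)oxy]benzoate
Product: 23 benzyl 2,4-bis(benzyloxy)-3-[(2,4-dihydroxy-6-propylbenzoyl)oxy]-6-propylbenzoate, via aldol adduct 22 (not isolated)
Conditions: Et3N (3 equiv), CH2Cl2, 0 °C to rt; then HCl (4 M in dioxane), rt
Reagents that add atoms: none
Why: Triethylamine enolizes the chain C2 methylene between the aryl ester and the C3 ketone, and this enolate adds to the C7 ketone to form the C2–C7 bond (C1–C6 of ring A) and the cyclic β-hydroxy diketone 22; acid then eliminates water and the C3 and C5 carbonyls tautomerize to the two phenols, aromatization being the driving force. The closest known reaction type is the cycloaromatization of 3,5,7-triketo esters released from diketo-dioxinones, which amine or carbonate bases convert into esters of resorcylic acids by intramolecular aldol condensation. Ring A is the only ring closed, in a 6-(enolendo)-exo-trig mode. No stereocentre remains, since the two of adduct 22 form without control and are erased on aromatization. The step needs chemoselectivity for the C2-to-C7 aldol over attack of the C5 enol oxygen or the C6 carbanion on the ester carbonyl (pyrone or acylphloroglucinol with loss of the ring-B phenoxide) and over aldol from the singly activated C8 methylene. The two ortho benzyloxy groups shield the ester carbonyl, the ketone is the better electrophile under a weak amine base in an aprotic solvent, and C2 is the only doubly activated carbon that can close a six-membered ring onto a ketone.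

Step 13
Reactants: 23 benzyl 2,4-bis(benzyloxy)-3-[(2,4-dihydroxy-6-propylbenzoyl)oxy]-6-propylbenzoate
Product: 24 benzyl 2,4-bis(benzyloxy)-3-[(2,4-dimethoxy-6-propylbenzoyl)oxy]-6-propylbenzoate
Conditions: MeI (excess), K2CO3, DMF, rt to 40 °C
Reagents that add atoms: iodomethane, CI
Why: Williamson O-methylation of the two ring-A phenols (the hydrogen-bonded ortho phenol being the slower) under carbonate should not cleave the doubly ortho-substituted depside ester, and no other free hydroxyl is present.

Step 14
Reactants: 24 benzyl 2,4-bis(benzyloxy)-3-[(2,4-dimethoxy-6-propylbenzoyl)oxy]-6-propylbenzoate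
Product: 25 2,4-dihydroxy-3-[(2,4-dimethoxy-6-propylbenzoyl)oxy]-6-propylbenzoic acid
Conditions: H2 (1 atm), 10% Pd/C, EtOAc, rt
Reagents that add atoms: none
Why: Catalytic hydrogenolysis cleaves the two benzyl ethers and the benzyl ester in one neutral operation, which spares the aryl ester and avoids base-promoted acyl migration to the neighbouring phenols or decarboxylation of the salicylic acid.

Compound list
1 | 5-propylbenzene-1,3-diol (divarinol) | CCCc1cc(O)cc(O)c1 | starting material
2 | 1,3-bis(benzyloxy)-5-propylbenzene | CCCc1cc(OCc2ccccc2)cc(OCc2ccccc2)c1 | intermediate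
3 | [2,6-bis(benzyloxy)-4-propylphenyl]lithium | CCCc1cc(OCc2ccccc2)c([Li])c(OCc2ccccc2)c1 | intermediate (not isolated)
4 | dimethyl [2,6-bis(benzyloxy)-4-propylphenyl]boronate | CCCc1cc(OCc2ccccc2)c(B(OC)OC)c(OCc2ccccc2)c1 | intermediate (not isolated)
5 | 2,6-bis(benzyloxy)-4-propylphenol | CCCc1cc(OCc2ccccc2)c(O)c(OCc2ccccc2)c1 | intermediate
6 | 2-(allyloxy)-1,3-bis(benzyloxy)-5-propylbenzene | CCCc1cc(OCc2ccccc2)c(OCC=C)c(OCc2ccccc2)c1 | intermediate
7 | N-{[3-(allyloxy)-2,4-bis(benzyloxy)-6-propylphenyl]methylidene}-N-methylmethanaminium chloride | CCCc1cc(OCc2ccccc2)c(OCC=C)c(OCc2ccccc2)c1C=[N+](C)C.[Cl-] | intermediate (not isolated)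
8 | 3-(allyloxy)-2,4-bis(benzyloxy)-6-propylbenzaldehyde | CCCc1cc(OCc2ccccc2)c(OCC=C)c(OCc2ccccc2)c1C=O | intermediate
9 | 3-(allyloxy)-2,4-bis(benzyloxy)-6-propylbenzoic acid | CCCc1cc(OCc2ccccc2)c(OCC=C)c(OCc2ccccc2)c1C(=O)O | intermediate
10 | benzyl 3-(allyloxy)-2,4-bis(benzyloxy)-6-propylbenzoate | CCCc1cc(OCc2ccccc2)c(OCC=C)c(OCc2ccccc2)c1C(=O)OCc1ccccc1 | intermediate
11 | benzyl 2,4-bis(benzyloxy)-3-hydroxy-6-propylbenzoate | CCCc1cc(OCc2ccccc2)c(O)c(OCc2ccccc2)c1C(=O)OCc1ccccc1 | intermediate
12 | butanoyl chloride | CCCC(=O)Cl | starting material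
13 | N-methoxy-N-methylbutanamide | CCCC(=O)N(C)OC | intermediate
14 | 2,2,6-trimethyl-4H-1,3-dioxin-4-one | CC1=CC(=O)OC(C)(C)O1 | starting material
15 | acetyl chloride | CC(=O)Cl | starting material
16 | lithium 2,2-dimethyl-6-methylidene-6H-1,3-dioxin-4-olate | [Li+].[O-]C1=CC(=C)OC(C)(C)O1 | intermediate (not isolated)
17 | 2,2-dimethyl-6-(2-oxopropyl)-4H-1,3-dioxin-4-one | CC(=O)CC1=CC(=O)OC(C)(C)O1 | intermediate
18 | dilithium dianion of 17 (ring enolate and terminal enolate) | [Li+].[Li+].C=C([O-])C=C1C=C([O-])OC(C)(C)O1 | intermediate (not isolated)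
19 | 6-(2,4-dioxoheptyl)-2,2-dimethyl-4H-1,3-dioxin-4-one | CCCC(=O)CC(=O)CC1=CC(=O)OC(C)(C)O1 | intermediate
20 | 3,5,7-trioxodec-1-en-1-one (acylketene) | CCCC(=O)CC(=O)CC(=O)C=C=O | intermediate (not isolated)
21 | benzyl 2,4-bis(benzyloxy)-6-propyl-3-[(3,5,7-trioxodecanoyl)oxy]benzoate | CCCC(=O)CC(=O)CC(=O)CC(=O)Oc1c(OCc2ccccc2)cc(CCC)c(C(=O)OCc2ccccc2)c1OCc1ccccc1 | intermediate
22 | benzyl 2,4-bis(benzyloxy)-3-[(2-hydroxy-4,6-dioxo-2-propylcyclohexane-1-carbonyl)oxy]-6-propylbenzoate (mixture of stereoisomers) | CCCC1(O)CC(=O)CC(=O)C1C(=O)Oc1c(OCc2ccccc2)cc(CCC)c(C(=O)OCc2ccccc2)c1OCc1ccccc1 | intermediate (not isolated)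
23 | benzyl 2,4-bis(benzyloxy)-3-[(2,4-dihydroxy-6-propylbenzoyl)oxy]-6-propylbenzoate | CCCc1cc(O)cc(O)c1C(=O)Oc1c(OCc2ccccc2)cc(CCC)c(C(=O)OCc2ccccc2)c1OCc1ccccc1 | intermediate
24 | benzyl 2,4-bis(benzyloxy)-3-[(2,4-dimethoxy-6-propylbenzoyl)oxy]-6-propylbenzoate | CCCc1cc(OC)cc(OC)c1C(=O)Oc1c(OCc2ccccc2)cc(CCC)c(C(=O)OCc2ccccc2)c1OCc1ccccc1 | intermediate
25 | 2,4-dihydroxy-3-[(2,4-dimethoxy-6-propylbenzoyl)oxy]-6-propylbenzoic acid | CCCc1cc(OC)cc(OC)c1C(=O)Oc1c(O)cc(CCC)c(C(=O)O)c1O | target

Total step count: 14. Longest linear sequence: 11 steps (steps 1–7, then 11–14); the dioxinone branch (steps 8–10) joins at step 11.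

Steps most likely to fail

1. Step 12. The aryl ester is a good leaving group, so lactonization by the C5 enol oxygen or Claisen closure from C6 may expel the ring-B phenoxide faster than the aldol closes. Fallback, setting out from 19 and returning to the route at 24: ring A would be closed on the dioxinone before the depside ester exists. Et3N in CH2Cl2 at rt should bring about the same aldol aromatization of 19 and give 7-hydroxy-2,2-dimethyl-5-propyl-4H-1,3-benzodioxin-4-one F1 with loss of water. Methylation of F1 with MeI and K2CO3 in acetone would give 7-methoxy-2,2-dimethyl-5-propyl-4H-1,3-benzodioxin-4-one F2 as the ring-A donor. Irradiation of F2 at 300 nm in CH2Cl2 in the presence of phenol 11 should expel acetone and form the transient quinoketene 3-methoxy-6-(oxomethylidene)-5-propylcyclohexa-2,4-dien-1-one F3 in the flask. Phenol 11 should add to F3 as it forms and give benzyl 2,4-bis(benzyloxy)-3-[(2-hydroxy-4-methoxy-6-propylbenzoyl)oxy]-6-propylbenzoate F4 as the depside. Methylation of the remaining phenol of F4 with MeI and K2CO3 in DMF rejoins the route at 24.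

2. Step 11. Capture of the acylketene by the doubly ortho-substituted phenol may be slow, so ketene dimerization, intramolecular enol lactonization and thermal reversal of the aryl ester could consume the chain. Fallback, setting out from 19 and returning to the route at 21: the ketene would first be trapped by a small, strong nucleophile and the acyl group transferred at room temperature. Heating 19 with 2-methylpropane-2-thiol in toluene in a sealed tube at 110 °C should give S-tert-butyl 3,5,7-trioxodecanethioate F5 with loss of acetone. Silver-promoted transacylation of F5 with phenol 11 (AgOCOCF3, THF, rt) would then deliver 21.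

3. Step 2. Benzylic deprotonation of the benzyl ethers followed by 1,2-Wittig rearrangement may compete with ring lithiation. Fallback, setting out from 1 and returning to the route at 6: the lithiation would be run on acetal ethers and the benzyl groups installed afterwards. MOMCl and i-Pr2NEt in CH2Cl2 should convert 1 into 1,3-bis(methoxymethoxy)-5-propylbenzene F6 as the lithiation substrate. Lithiation of F6 with n-BuLi in THF at 0 °C, then B(OMe)3 and H2O2, would give 2,6-bis(methoxymethoxy)-4-propylphenol F7 by the same borylation and oxidation. Allyl bromide and K2CO3 in DMF would turn F7 into 2-(allyloxy)-1,3-bis(methoxymethoxy)-5-propylbenzene F8 by O-allylation. Treatment of F8 with HCl in MeOH would release 2-(allyloxy)-5-propylbenzene-1,3-diol F9 as the free diol, and benzylation of F9 with BnBr and K2CO3 in DMF would give 6.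

Further compounds
F1 | step 12 | 7-hydroxy-2,2-dimethyl-5-propyl-4H-1,3-benzodioxin-4-one | CCCc1cc(O)cc2OC(C)(C)OC(=O)c12
F2 | step 12 | 7-methoxy-2,2-dimethyl-5-propyl-4H-1,3-benzodioxin-4-one | CCCc1cc(OC)cc2OC(C)(C)OC(=O)c12
F3 | step 12 | 3-methoxy-6-(oxomethylidene)-5-propylcyclohexa-2,4-dien-1-one | CCCC1=CC(OC)=CC(=O)C1=C=O
F4 | step 12 | benzyl 2,4-bis(benzyloxy)-3-[(2-hydroxy-4-methoxy-6-propylbenzoyl)oxy]-6-propylbenzoate | CCCc1cc(OC)cc(O)c1C(=O)Oc1c(OCc2ccccc2)cc(CCC)c(C(=O)OCc2ccccc2)c1OCc1ccccc1
F5 | step 11 | S-tert-butyl 3,5,7-trioxodecanethioate | CCCC(=O)CC(=O)CC(=O)CC(=O)SC(C)(C)C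
F6 | step 2 | 1,3-bis(methoxymethoxy)-5-propylbenzene | CCCc1cc(OCOC)cc(OCOC)c1
F7 | step 2 | 2,6-bis(methoxymethoxy)-4-propylphenol | CCCc1cc(OCOC)c(O)c(OCOC)c1
F8 | step 2 | 2-(allyloxy)-1,3-bis(methoxymethoxy)-5-propylbenzene | CCCc1cc(OCOC)c(OCC=C)c(OCOC)c1
F9 | step 2 | 2-(allyloxy)-5-propylbenzene-1,3-diol | CCCc1cc(O)c(OCC=C)c(O)c1
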